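**Remark on the chemistry.** Unit 1 is the 7-methoxyflavone and unit 2 is the flavone whose C6 carries the ether oxygen. After step 7, ring A of unit 2 is mirror-symmetric, so counting the ketene carbonyl carbon of 13 as C7 and not C5 is bookkeeping only. With that count the key step forms C7–C8 and C4a–C8a. Bromovinyl ether 3 is expected as a Z-rich mixture of geometric isomers; either isomer serves.

## Analysis of the target

Neocryptomerin (35) is made of two flavone units joined by a diaryl ether. The ether oxygen links C4' of ring B of unit 1 (5-hydroxy-7-methoxyflavone) to C6 of ring A of unit 2 (a 5,7,4'-trihydroxyflavone). The molecule has no stereocentre, so every selectivity question is one of regio- or chemoselectivity. The sensitive functions are four phenols (two chelated to the C4 carbonyls), two base-labile 4-pyranone rings, and one methyl ether at O7 of unit 1 that must survive while every other oxygen is set free. The real difficulty is the ether oxygen on C6 of unit 2. That carbon lies between the oxygen-bearing carbons C5 and C7, so a coupling there meets a hindered, electron-rich site. Any route must also exclude the isomeric 8-aryloxy series, which can arise from the wrong ring closure or from acid-induced opening and reclosure of a 5-hydroxypyranone (Wessely–Moser isomerisation). The strategy rests on ring A of unit 2: C5, C6, C7 and C8a all carry oxygen in a 1,2,3,5-pattern. Each of these carbons can be traced to a ketene carbonyl carbon or to the oxygen-bearing carbon of an ynol ether, and the C6–O–aryl bond to an aryloxyacetic acid. Ring A can therefore be built around the ether instead of being etherified afterwards.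

## Retrosynthetic reasoning

**35 from 34.** The last disconnection cuts three O–isopropyl bonds (O5 and O7 of unit 2, O4' of its ring B) and the O–methyl bond at O5 of unit 1. Isopropyl ethers fall to a boron Lewis acid at low temperature, and a methyl ether falls only where the neighbouring carbonyl chelates. The methyl ether at O7 of unit 1 is thus distinguished by its position, not by a separate protecting group, and one operation ends the synthesis.

**34 from 29 and 31.** Ring C of unit 1 is cut at C4–C4a, C3–C4 and O1–C2, with C4 added as a one-carbon carbonyl unit. Ring A of unit 1 is a plain phloroglucinol pattern that comes from 30 through iodophenol 31, so the whole of unit 1 can be attached in one carbonylative annulation to the alkyne of 29. The forward step runs in an amine without hydroxide, which the finished pyranone of unit 2 tolerates. It must close in the 6-endo mode.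

**29 from 26 and 27.** The aryl–alkynyl bond is cut (through silyl alkyne 28). The bromine on the phenoxy ring is a silent handle carried from 10, so it must survive every step before this one.

**26 from 22 and 23.** Ring C of unit 2 is cut at O1–C2 and at the C2–C3 bond through chalcone 24. This needs only a 2'-hydroxyacetophenone and an aldehyde. The hydroxide-mediated condensation is placed before any flavone exists.

**22 from 20.** The bond from C4a to the acetyl carbon is cut. Phenol 20 is mirror-symmetric, its para position is blocked by the aryloxy group, and its two free positions are equivalent and ortho to the hydroxyl. Acylation can give only one ketone, and the free hydroxyl is by construction the one that becomes O1. The 8-aryloxy series is excluded structurally.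

**20 from 18.** This is a protecting-group interchange through 19: the lone free hydroxyl of 18 is isopropylated and the single silyl group is removed. What is gained is that the silyl group of 18 marks the future O1 among four ring oxygens.

**18 from 13 and 9.** The key disconnection cuts C7–C8 and C4a–C8a of unit 2 and takes ring A apart into a cyclobutenone and an ynol ether. The cut is made here because every oxygen and the ether bond are then placed by ring construction. No coupling at the flanked C6 is needed: the C6–O–aryl bond is already present in 13. The forward step must deliver one regioisomer, with the silyloxy carbon para to the aryloxy carbon.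

**13 from 11 and 5.** The cyclobutenone is cut across two ring bonds into aryloxyketene 12 (from acid chloride 11, itself from acid 10) and alkoxyalkyne 5. The polarity of 5 fixes the 3-alkoxy-4-aryloxy pattern.

**5 from 1, and 9 from 6.** The two alkynes are reduced to a vinyl ether (through 2, 3 and 4) and to acetylene (through 7 and 8). The isopropyl group in 5 is chosen so that, after step 7, both flanking oxygens of ring A carry the same Lewis-acid-labile group.

## Alternatives that were turned down

**Alternative 1: ring B of unit 1 grown on the ether oxygen from a 2-pyranone.**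
- Disconnection: C2'–C3' and C1'–C6' of ring B of unit 1.
- Forward key step: pyranone A1, which carries the C6 oxygen of unit 2 at its C4, adds as a diene across the triple bond of ethynylchromone A2. Decarboxylative aromatisation of the bridged lactone gives A3.
- For it: the union is late, convergent and reagent-free. The donor at C4 of A1 and the acceptor character of A2 match in polarity, so the para orientation is favoured. No palladium carbonylation is needed. On convergence it is stronger than the chosen route.
- Against it: A1 presupposes that the oxygen on C6 of unit 2 is already in place and free for etherification. The 5,6,7-trioxygenated ring must therefore be built and differentiated by other means, which is the central problem of the target. Pyranone cycloadditions need high temperatures. A2 is a doubly activated acceptor prone to polymerisation and to oxa-Michael addition by the free 5-hydroxyl of A1. From A3 the end game needs two different deprotections (benzyl removal and selective demethylation at O5).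
- Comparison: the chosen route is more linear, but it makes the hard ring itself (13 and 9 to 18) and ends with a single deprotection.

**Alternative 2: anodic C–H etherification installs O1 on ring A of unit 2.**
- Disconnection: O1–C8a of unit 2.
- Forward key step: anodic oxidation of 1,3-diketone A4 in a fluorinated alcohol electrolyte joins the enol oxygen to the only unsubstituted ortho carbon of the trioxygenated ring and gives flavone A5.
- For it: ring A needs only three oxygens before the key step. The 6- versus 8-regiochemistry is fixed by the substitution pattern of A4, which is as secure as in the chosen route. The oxidant is traceless.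
- Against it: the diaryl ether of A4 sits on the middle oxygen of a 2,3,4-trioxygenated aryl ketone, so it must itself come from arylation of an oxygen between two oxygenated carbons. The hindered coupling is moved, not removed. A4 holds three oxidisable electron-rich rings and an enol whose carbon terminus can also attack (five-membered closure), so the chemoselectivity of the radical-cation step is open. From A5, unit 1 must still be raised from the ester in several steps.
- Comparison: step count is similar, but the chosen key step is a thermal pericyclic cascade whose regiochemistry follows from reagent polarity, and the O1 oxygen is marked in advance by the silyl group of 18.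

**Alternative 3: a methoxypyranone recyclised to ring A of unit 1 with the lone methyl ether in place.**
- Disconnection: C4a–C5 and O1–C2 of unit 1.
- Forward key step: a magnesium alkoxide in the parent alcohol opens the pyranone of A6. The doubly activated methylene closes ring A on the liberated ester, and either of the two equivalent phenoxides adds to the ynone to give A7.
- For it: the methyl ether at O7 of unit 1 is set from the start and is never confused with O5. On this point it is stronger than the chosen route, which relies on chelation-controlled demethylation in step 16. Two rings form in one operation.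
- Against it: it spends its key step on the easy ring. Ring A of unit 1 is a simple phloroglucinol pattern that the chosen route takes from 30. A6 already contains the complete unit 2 with its C6 ether, which must be solved separately and then carried through a long linear build-up of a polycarbonyl ynone. That ynone offers the alkoxide several competing sites (conjugate addition, relactonisation, five-membered closure). Three benzyl ethers remain to be removed from A7.
- Comparison: the chosen route gives up the built-in methyl ether differentiation and in return solves the flanked ether of unit 2 by construction.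

Key step: step 6

## Route

**Step 1**
Reactants: 1 isopropyl vinyl ether
Product: 3 (Z)-1-bromo-2-isopropoxyethene, via 1,2-dibromo-1-isopropoxyethane 2 (not isolated)
Conditions: Br2, pentane, −78 °C; then PhNEt2, 95 °C, distil
Reagents that add atoms: bromine, BrBr
Why: Bromine adds across the enol ether double bond and the tertiary aniline removes HBr from the alpha-bromo ether through its oxocarbenium ion, the classical addition–elimination route to 2-halovinyl ethers; the geometry of 3 disappears in step 2.

**Step 2**
Reactants: 3 (Z)-1-bromo-2-isopropoxyethene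
Product: 5 isopropoxyacetylene, via sodium isopropoxyacetylide 4 (not isolated)
Conditions: NaNH2 (2.2 equiv), NH3 (l), −33 °C; then H2O, pentane extraction, used as a titrated solution
Reagents that add atoms: none
Why: Anti E2 elimination of HBr (the hydrogen on the oxygen-bearing carbon is trans to bromine in the Z isomer) gives the alkoxyalkyne, which the second equivalent of amide stores as its acetylide until the quench; this is the standard dehydrohalogenation route to alkoxyacetylenes.

**Step 3**
Reactants: 6 acetylene
Product: 9 (triisopropylsilyloxy)acetylene, via lithium acetylide 7 (not isolated), via lithium ethynolate 8 (not isolated)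
Conditions: n-BuLi, THF, −78 °C; t-BuOOLi (from t-BuOOH and LiN(SiMe3)2), −78 → −20 °C; i-Pr3SiOTf, −78 → 0 °C
Reagents that add atoms: tert-butyl hydroperoxide, CC(C)(C)OO; triisopropylsilyl trifluoromethanesulfonate, CC(C)[Si](C(C)C)(C(C)C)OS(=O)(=O)C(F)(F)F
Why: The lithium acetylide is oxidised at carbon by lithium tert-butyl peroxide (attack on the peroxide oxygen, tert-butoxide leaves), the known conversion of lithium alkynides into lithium ynolates, and the bulky silyl triflate then silylates the ynolate on oxygen; the mixture is kept at or below −20 °C so that monolithium acetylide does not disproportionate.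

**Step 4**
Reactants: 10 (4-bromophenoxy)acetic acid
Product: 11 (4-bromophenoxy)acetyl chloride
Conditions: (COCl)2, DMF (cat.), CH2Cl2, 0 °C → rt
Reagents that add atoms: oxalyl chloride, ClC(=O)C(=O)Cl
Why: Standard acid chloride formation through the chloroiminium species formed from DMF; the aryl ether and aryl bromide are inert.

**Step 5**
Reactants: 11 (4-bromophenoxy)acetyl chloride; 5 isopropoxyacetylene
Product: 13 4-(4-bromophenoxy)-3-isopropoxycyclobut-2-en-1-one (racemic), via (4-bromophenoxy)ketene 12 (not isolated)
Conditions: Et3N, Et2O, 0 °C → rt, slow addition of 11 to 5 (2 equiv)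
Reagents that add atoms: none
Why: Dehydrochlorination gives aryloxyketene 12, which the electron-rich alkyne 5 traps in a (2+2) cycloaddition, the standard access to 4-substituted 3-alkoxycyclobutenones; the nucleophilic CH terminus of 5 bonds to the ketene carbonyl carbon, which fixes the 3-alkoxy-4-aryloxy pattern, and slow addition keeps 12 dilute against dimerisation. The C4 stereocentre forms racemic and is erased in step 6.

**Step 6**
Reactants: 13 4-(4-bromophenoxy)-3-isopropoxycyclobut-2-en-1-one; 9 (triisopropylsilyloxy)acetylene
Product: 18 2-(4-bromophenoxy)-3-isopropoxy-5-(triisopropylsilyloxy)phenol, via vinylketene 14 (not isolated), via vinylcyclobutenone 15 (not isolated), via dienylketene 16 (not isolated), via cyclohexadienone 17 (not isolated)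
Conditions: 9 (2 equiv), toluene (0.3 M), 80 °C, then 110 °C, sealed tube
Reagents that add atoms: none
Why: Thermal four-electron conrotatory opening of 13 should give vinylketene 14, with the aryloxy donor at C4 rotating outward as donors do, so that hydrogen and not the aryloxy group sits inside at the later closure. The electron-rich ynol ether 9 then adds across the ketene C=C bond in a (2+2) cycloaddition: its nucleophilic CH terminus bonds to the electrophilic ketene carbonyl carbon and its silyloxy-bearing carbon to the ketene alpha carbon, giving 15; these are the bonds counted as C7–C8 and C4a–C8a of unit 2. Reversible four-electron opening of 15 leads to dienylketene 16, whose thermal six-electron disrotatory electrocyclisation closes ring A onto the ketene carbon, and enolisation of dienone 17 delivers phenol 18. The closest known reaction type is the Danheiser benzannulation of cyclobutenones with trialkylsilyloxyalkynes to resorcinol monosilyl ethers; 13 differs in carrying two oxygen substituents. No stereocentre is formed and the one in 13 is lost. The step needs regioselectivity in the (2+2) event, which the polarity of 9 secures by placing the silyloxy carbon para to the aryloxy carbon, and chemoselectivity for capture of 14 by 9 over dimerisation or acylation of the product phenol, for which 9 is used in excess and the hindered, hydrogen-bonded hydroxyl of 18 helps.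

**Step 7**
Reactants: 18 2-(4-bromophenoxy)-3-isopropoxy-5-(triisopropylsilyloxy)phenol
Product: 19 [4-(4-bromophenoxy)-3,5-diisopropoxyphenoxy]triisopropylsilane
Conditions: i-PrOH, PPh3, DIAD, THF, 0 °C → rt
Reagents that add atoms: propan-2-ol, CC(C)O
Why: Mitsunobu etherification of a phenol with a secondary alcohol runs under neutral conditions, so the aryl silyl ether is not exposed to base-induced cleavage that would scramble the oxygen pattern; apart from the silyl group the product is mirror-symmetric.

**Step 8**
Reactants: 19 [4-(4-bromophenoxy)-3,5-diisopropoxyphenoxy]triisopropylsilane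
Product: 20 4-(4-bromophenoxy)-3,5-diisopropoxyphenol
Conditions: TBAF, THF, 0 °C
Reagents that add atoms: none
Why: Fluoride cleaves the aryl silyl ether selectively; isopropyl ethers, the diaryl ether and the aryl bromide are inert, and the symmetric phenol results with its free hydroxyl at the future O1.

**Step 9**
Reactants: 20 4-(4-bromophenoxy)-3,5-diisopropoxyphenol
Product: 22 1-[3-(4-bromophenoxy)-6-hydroxy-2,4-diisopropoxyphenyl]ethan-1-one, via ketiminium chloride 21 (not isolated)
Conditions: MeCN, ZnCl2, HCl (g), Et2O, 0 °C; then H2O, 90 °C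
Reagents that add atoms: acetonitrile, CC#N; water, O
Why: Houben–Hoesch acylation: the nitrilium species attacks the only free positions of the phloroglucinol-type ring, which are equivalent and ortho to the hydroxyl (the para position is blocked by the aryloxy group), so only one ketone can form on hydrolysis of 21. The conditions are gentler towards isopropyl ethers than aluminium- or boron-halide Friedel–Crafts or Fries conditions.

**Step 10**
Reactants: 22 1-[3-(4-bromophenoxy)-6-hydroxy-2,4-diisopropoxyphenyl]ethan-1-one; 23 4-isopropoxybenzaldehyde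
Product: 24 (E)-1-[3-(4-bromophenoxy)-6-hydroxy-2,4-diisopropoxyphenyl]-3-(4-isopropoxyphenyl)prop-2-en-1-one
Conditions: KOH, EtOH, rt
Reagents that add atoms: none
Why: Claisen–Schmidt condensation of the methyl ketone with a non-enolisable aldehyde; dehydration gives the conjugated E-chalcone, and the base step is done before any pyranone ring exists.

**Step 11**
Reactants: 24 (E)-1-[3-(4-bromophenoxy)-6-hydroxy-2,4-diisopropoxyphenyl]-3-(4-isopropoxyphenyl)prop-2-en-1-one
Product: 26 6-(4-bromophenoxy)-5,7-diisopropoxy-2-(4-isopropoxyphenyl)-4H-chromen-4-one, via flavanone 25 (not isolated)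
Conditions: I2 (10 mol %), DMSO, 120 °C
Reagents that add atoms: none
Why: Iodine-catalysed oxidative cyclisation of a 2'-hydroxychalcone: oxa-Michael closure to flavanone 25, alpha-iodination and loss of HI give the flavone, with DMSO reoxidising iodide. The hydroxyl that closes the ring is the one unmasked in step 8, so the aryloxy group ends at C6.

**Step 12**
Reactants: 26 6-(4-bromophenoxy)-5,7-diisopropoxy-2-(4-isopropoxyphenyl)-4H-chromen-4-one; 27 (trimethylsilyl)acetylene
Product: 28 5,7-diisopropoxy-2-(4-isopropoxyphenyl)-6-{4-[(trimethylsilyl)ethynyl]phenoxy}-4H-chromen-4-one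
Conditions: PdCl2(PPh3)2 (3 mol %), CuI (5 mol %), Et3N, DMF, 80 °C
Reagents that add atoms: none
Why: Sonogashira coupling of the aryl bromide with a silyl-capped alkyne; the flavone and the ethers are inert to the amine and to zerovalent palladium.

**Step 13**
Reactants: 28 5,7-diisopropoxy-2-(4-isopropoxyphenyl)-6-{4-[(trimethylsilyl)ethynyl]phenoxy}-4H-chromen-4-one
Product: 29 6-(4-ethynylphenoxy)-5,7-diisopropoxy-2-(4-isopropoxyphenyl)-4H-chromen-4-one
Conditions: K2CO3 (cat.), MeOH/THF, rt
Reagents that add atoms: none
Why: Methanolysis of the alkynyl C–Si bond under mild carbonate catalysis, which a 2-arylchromone tolerates at room temperature.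

**Step 14**
Reactants: 30 3,5-dimethoxyphenol
Product: 31 2-iodo-3,5-dimethoxyphenol
Conditions: NIS, MeCN, −20 → 0 °C
Reagents that add atoms: N-iodosuccinimide, O=C1CCC(=O)N1I
Why: Electrophilic iodination of a highly activated phenol; C2 (flanked by hydroxyl and methoxy) is less hindered than C4 (flanked by two methoxy groups) and should be favoured, and any C4 isomer is removed by chromatography.

**Step 15**
Reactants: 29 6-(4-ethynylphenoxy)-5,7-diisopropoxy-2-(4-isopropoxyphenyl)-4H-chromen-4-one; 31 2-iodo-3,5-dimethoxyphenol
Product: 34 6-[4-(5,7-dimethoxy-4-oxo-4H-chromen-2-yl)phenoxy]-5,7-diisopropoxy-2-(4-isopropoxyphenyl)-4H-chromen-4-one, via alkynone 32 (not isolated), via enaminone 33 (not isolated)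
Conditions: CO (10 bar), PdCl2(dppf) (5 mol %), Et2NH, 100 °C
Reagents that add atoms: carbon monoxide, [C-]#[O+]
Why: Palladium-catalysed carbonylative annulation of an ortho-iodophenol with a terminal alkyne: oxidative addition of 31 to zerovalent palladium, CO insertion and coupling with 29 give alkynone 32. The secondary amine adds to the ynone to give enaminone 33 and the phenol then displaces the amine at the beta carbon, which enforces the 6-endo (flavone) over the 5-exo (aurone) mode. The medium contains no hydroxide, so the pyranone of unit 2 is not degraded.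

**Step 16**
Reactants: 34 6-[4-(5,7-dimethoxy-4-oxo-4H-chromen-2-yl)phenoxy]-5,7-diisopropoxy-2-(4-isopropoxyphenyl)-4H-chromen-4-one
Product: 35 neocryptomerin
Conditions: BCl3 (excess), CH2Cl2, −78 → 0 °C; then H2O
Reagents that add atoms: none
Why: BCl3 cleaves secondary alkyl aryl ethers at low temperature and cleaves a methyl ether only where chelation to the neighbouring carbonyl assists, so the three isopropyl groups and the O5 methyl of unit 1 are removed while the O7 methyl stays. Low temperature and the absence of hot protic acid avoid opening and reclosure of the 5-hydroxypyranone rings.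

## Compound list

1 | isopropyl vinyl ether | C=COC(C)C | starting material
2 | 1,2-dibromo-1-isopropoxyethane (racemic) | BrCC(Br)OC(C)C | intermediate
3 | (Z)-1-bromo-2-isopropoxyethene | Br/C=C\OC(C)C | intermediate
4 | sodium isopropoxyacetylide | [Na+].[C-]#COC(C)C | intermediate
5 | isopropoxyacetylene | C#COC(C)C | intermediate
6 | acetylene | C#C | starting material
7 | lithium acetylide | [Li+].[C-]#C | intermediate
8 | lithium ethynolate | [Li+].[O-]C#C | intermediate
9 | (triisopropylsilyloxy)acetylene | C#CO[Si](C(C)C)(C(C)C)C(C)C | intermediate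
10 | (4-bromophenoxy)acetic acid | OC(=O)COc1ccc(Br)cc1 | starting material
11 | (4-bromophenoxy)acetyl chloride | ClC(=O)COc1ccc(Br)cc1 | intermediate
12 | (4-bromophenoxy)ketene | O=C=COc1ccc(Br)cc1 | intermediate
13 | 4-(4-bromophenoxy)-3-isopropoxycyclobut-2-en-1-one (racemic) | CC(C)OC1=CC(=O)C1Oc1ccc(Br)cc1 | intermediate
14 | (3Z)-4-(4-bromophenoxy)-3-isopropoxybuta-1,3-dien-1-one | O=C=C/C(OC(C)C)=C/Oc1ccc(Br)cc1 | intermediate
15 | 4-[(Z)-2-(4-bromophenoxy)-1-isopropoxyethenyl]-3-(triisopropylsilyloxy)cyclobut-2-en-1-one (racemic) | O=C1C=C(O[Si](C(C)C)(C(C)C)C(C)C)C1/C(OC(C)C)=C/Oc1ccc(Br)cc1 | intermediate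
16 | (3E,5Z)-6-(4-bromophenoxy)-5-isopropoxy-3-(triisopropylsilyloxy)hexa-1,3,5-trien-1-one | O=C=C/C(O[Si](C(C)C)(C(C)C)C(C)C)=C\C(OC(C)C)=C\Oc1ccc(Br)cc1 | intermediate
17 | 6-(4-bromophenoxy)-5-isopropoxy-3-(triisopropylsilyloxy)cyclohexa-2,4-dien-1-one (racemic) | O=C1C=C(O[Si](C(C)C)(C(C)C)C(C)C)C=C(OC(C)C)C1Oc1ccc(Br)cc1 | intermediate
18 | 2-(4-bromophenoxy)-3-isopropoxy-5-(triisopropylsilyloxy)phenol | CC(C)Oc1cc(O[Si](C(C)C)(C(C)C)C(C)C)cc(O)c1Oc1ccc(Br)cc1 | intermediate
19 | [4-(4-bromophenoxy)-3,5-diisopropoxyphenoxy]triisopropylsilane | CC(C)Oc1cc(O[Si](C(C)C)(C(C)C)C(C)C)cc(OC(C)C)c1Oc1ccc(Br)cc1 | intermediate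
20 | 4-(4-bromophenoxy)-3,5-diisopropoxyphenol | CC(C)Oc1cc(O)cc(OC(C)C)c1Oc1ccc(Br)cc1 | intermediate
21 | 1-[3-(4-bromophenoxy)-6-hydroxy-2,4-diisopropoxyphenyl]ethan-1-iminium chloride | CC(=[NH2+])c1c(O)cc(OC(C)C)c(Oc2ccc(Br)cc2)c1OC(C)C.[Cl-] | intermediate
22 | 1-[3-(4-bromophenoxy)-6-hydroxy-2,4-diisopropoxyphenyl]ethan-1-one | CC(=O)c1c(O)cc(OC(C)C)c(Oc2ccc(Br)cc2)c1OC(C)C | intermediate
23 | 4-isopropoxybenzaldehyde | CC(C)Oc1ccc(C=O)cc1 | starting material
24 | (E)-1-[3-(4-bromophenoxy)-6-hydroxy-2,4-diisopropoxyphenyl]-3-(4-isopropoxyphenyl)prop-2-en-1-one | CC(C)Oc1ccc(/C=C/C(=O)c2c(O)cc(OC(C)C)c(Oc3ccc(Br)cc3)c2OC(C)C)cc1 | intermediate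
25 | 6-(4-bromophenoxy)-5,7-diisopropoxy-2-(4-isopropoxyphenyl)chroman-4-one (racemic) | CC(C)Oc1ccc(cc1)C1CC(=O)c2c(O1)cc(OC(C)C)c(Oc3ccc(Br)cc3)c2OC(C)C | intermediate
26 | 6-(4-bromophenoxy)-5,7-diisopropoxy-2-(4-isopropoxyphenyl)-4H-chromen-4-one | CC(C)Oc1ccc(cc1)-c1cc(=O)c2c(o1)cc(OC(C)C)c(Oc3ccc(Br)cc3)c2OC(C)C | intermediate
27 | (trimethylsilyl)acetylene | C#C[Si](C)(C)C | starting material
28 | 5,7-diisopropoxy-2-(4-isopropoxyphenyl)-6-{4-[(trimethylsilyl)ethynyl]phenoxy}-4H-chromen-4-one | CC(C)Oc1ccc(cc1)-c1cc(=O)c2c(o1)cc(OC(C)C)c(Oc3ccc(C#C[Si](C)(C)C)cc3)c2OC(C)C | intermediate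
29 | 6-(4-ethynylphenoxy)-5,7-diisopropoxy-2-(4-isopropoxyphenyl)-4H-chromen-4-one | CC(C)Oc1ccc(cc1)-c1cc(=O)c2c(o1)cc(OC(C)C)c(Oc3ccc(C#C)cc3)c2OC(C)C | intermediate
30 | 3,5-dimethoxyphenol | COc1cc(O)cc(OC)c1 | starting material
31 | 2-iodo-3,5-dimethoxyphenol | COc1cc(O)c(I)c(OC)c1 | intermediate
32 | 6-{4-[3-(2-hydroxy-4,6-dimethoxyphenyl)-3-oxoprop-1-yn-1-yl]phenoxy}-5,7-diisopropoxy-2-(4-isopropoxyphenyl)-4H-chromen-4-one | COc1cc(O)c(C(=O)C#Cc2ccc(Oc3c(OC(C)C)cc4oc(-c5ccc(OC(C)C)cc5)cc(=O)c4c3OC(C)C)cc2)c(OC)c1 | intermediate
33 | 6-{4-[(E)-1-(diethylamino)-3-(2-hydroxy-4,6-dimethoxyphenyl)-3-oxoprop-1-en-1-yl]phenoxy}-5,7-diisopropoxy-2-(4-isopropoxyphenyl)-4H-chromen-4-one (geometry of no consequence) | CCN(CC)/C(=C/C(=O)c1c(O)cc(OC)cc1OC)c1ccc(Oc2c(OC(C)C)cc3oc(-c4ccc(OC(C)C)cc4)cc(=O)c3c2OC(C)C)cc1 | intermediate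
34 | 6-[4-(5,7-dimethoxy-4-oxo-4H-chromen-2-yl)phenoxy]-5,7-diisopropoxy-2-(4-isopropoxyphenyl)-4H-chromen-4-one | COc1cc(OC)c2c(=O)cc(-c3ccc(Oc4c(OC(C)C)cc5oc(-c6ccc(OC(C)C)cc6)cc(=O)c5c4OC(C)C)cc3)oc2c1 | intermediate
35 | neocryptomerin, 5,7-dihydroxy-6-[4-(5-hydroxy-7-methoxy-4-oxo-4H-chromen-2-yl)phenoxy]-2-(4-hydroxyphenyl)-4H-chromen-4-one | COc1cc(O)c2c(=O)cc(-c3ccc(Oc4c(O)cc5oc(-c6ccc(O)cc6)cc(=O)c5c4O)cc3)oc2c1 | target

## Step count and least certain steps

Total step count: 16. Longest linear sequence: 13 steps (steps 1, 2, 5, 6, 7, 8, 9, 10, 11, 12, 13, 15, 16).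

**Step 6 (key step).** Capture of vinylketene 14 by 9 may be outrun by ketene dimerisation or by acylation of the phenolic product. The 3-isopropoxy group also stabilises 13 as a vinylogous ester, which may push the ring-opening temperature to where the silyl ynol ether decomposes. The fallback gives up the ring construction and accepts an arylation at the flanked oxygen. It sets out from aldehyde 23 and comes back at chalcone 24. Commercial 2',4',6'-trihydroxyacetophenone is isopropylated twice (2-bromopropane, K2CO3, DMF; the chelated hydroxyl stays free) to 1-(2-hydroxy-4,6-diisopropoxyphenyl)ethan-1-one F1. Elbs persulfate oxidation (K2S2O8, aqueous NaOH, then hot dilute HCl) introduces the para hydroxyl and gives 1-(3,6-dihydroxy-2,4-diisopropoxyphenyl)ethan-1-one F2. Claisen–Schmidt condensation of F2 with 23 gives (E)-1-(3,6-dihydroxy-2,4-diisopropoxyphenyl)-3-(4-isopropoxyphenyl)prop-2-en-1-one F3. The non-chelated hydroxyl between the two isopropoxy groups is then arylated with bis(4-bromophenyl)iodonium triflate (K2CO3, MeCN) to give 24.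

**Step 3.** Monolithium acetylide may disproportionate before oxygen transfer is complete, and silylation may go partly to carbon. The fallback sets out from 27 and comes back at 18. Deprotonation, peroxide oxidation and O-silylation as in step 3, applied to the thermally stable lithium (trimethylsilyl)acetylide, give 1-(triisopropylsilyloxy)-2-(trimethylsilyl)acetylene F4. Benzannulation of 13 with F4 under the conditions of step 6 gives 2-(4-bromophenoxy)-3-isopropoxy-5-(triisopropylsilyloxy)-6-(trimethylsilyl)phenol F5. Ipso-protodesilylation of the activated aryl silane (CF3CO2H, CH2Cl2, 0 °C) returns 18.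

**Step 9.** An isopropyl ether, above all the one ortho to the new iminium group, may be cleaved with zinc assistance, which would open the way to closure on the wrong oxygen. The phenol may also be O-imidated instead of C-acylated. The fallback avoids acid. It sets out from 20 and comes back at 22. Ortho-formylation with MgCl2, Et3N and paraformaldehyde in MeCN (Casnati–Skattebøl formylation) gives 3-(4-bromophenoxy)-6-hydroxy-2,4-diisopropoxybenzaldehyde F6. Excess MeMgBr in THF at 0 °C gives 4-(4-bromophenoxy)-2-(1-hydroxyethyl)-3,5-diisopropoxyphenol F7. Benzylic oxidation with MnO2 in CH2Cl2 gives 22.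

**Step 15.** Coupling may occur without CO insertion (leading on to a 2-arylbenzofuran), the alkynone may close in the five-membered mode, and oxidative addition into the doubly ortho-substituted, electron-rich iodide may be slow. The fallback is a Baker–Venkataraman sequence. It sets out from 26 and comes back at 34. Palladium-catalysed hydroxycarbonylation (Pd(OAc)2, Xantphos, CO, K2CO3, H2O/dioxane) gives 4-{[5,7-diisopropoxy-2-(4-isopropoxyphenyl)-4-oxo-4H-chromen-6-yl]oxy}benzoic acid F8. Esterification with commercial 1-(2-hydroxy-4,6-dimethoxyphenyl)ethan-1-one (EDC, DMAP, CH2Cl2) gives 2-acetyl-3,5-dimethoxyphenyl 4-{[5,7-diisopropoxy-2-(4-isopropoxyphenyl)-4-oxo-4H-chromen-6-yl]oxy}benzoate F9. Acyl migration with LiN(SiMe3)2 in THF (−78 → 0 °C) gives 1-(2-hydroxy-4,6-dimethoxyphenyl)-3-(4-{[5,7-diisopropoxy-2-(4-isopropoxyphenyl)-4-oxo-4H-chromen-6-yl]oxy}phenyl)propane-1,3-dione F10. Cyclodehydration (p-TsOH, toluene, 80 °C) gives 34.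

## Further compounds

F1 | step 6 | 1-(2-hydroxy-4,6-diisopropoxyphenyl)ethan-1-one | CC(=O)c1c(O)cc(OC(C)C)cc1OC(C)C
F2 | step 6 | 1-(3,6-dihydroxy-2,4-diisopropoxyphenyl)ethan-1-one | CC(=O)c1c(O)cc(OC(C)C)c(O)c1OC(C)C
F3 | step 6 | (E)-1-(3,6-dihydroxy-2,4-diisopropoxyphenyl)-3-(4-isopropoxyphenyl)prop-2-en-1-one | CC(C)Oc1ccc(/C=C/C(=O)c2c(O)cc(OC(C)C)c(O)c2OC(C)C)cc1
F4 | step 3 | 1-(triisopropylsilyloxy)-2-(trimethylsilyl)acetylene | C[Si](C)(C)C#CO[Si](C(C)C)(C(C)C)C(C)C
F5 | step 3 | 2-(4-bromophenoxy)-3-isopropoxy-5-(triisopropylsilyloxy)-6-(trimethylsilyl)phenol | CC(C)Oc1cc(O[Si](C(C)C)(C(C)C)C(C)C)c([Si](C)(C)C)c(O)c1Oc1ccc(Br)cc1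
F6 | step 9 | 3-(4-bromophenoxy)-6-hydroxy-2,4-diisopropoxybenzaldehyde | O=Cc1c(O)cc(OC(C)C)c(Oc2ccc(Br)cc2)c1OC(C)C
F7 | step 9 | 4-(4-bromophenoxy)-2-(1-hydroxyethyl)-3,5-diisopropoxyphenol (racemic) | CC(O)c1c(O)cc(OC(C)C)c(Oc2ccc(Br)cc2)c1OC(C)C
F8 | step 15 | 4-{[5,7-diisopropoxy-2-(4-isopropoxyphenyl)-4-oxo-4H-chromen-6-yl]oxy}benzoic acid | CC(C)Oc1ccc(cc1)-c1cc(=O)c2c(o1)cc(OC(C)C)c(Oc3ccc(cc3)C(=O)O)c2OC(C)C
F9 | step 15 | 2-acetyl-3,5-dimethoxyphenyl 4-{[5,7-diisopropoxy-2-(4-isopropoxyphenyl)-4-oxo-4H-chromen-6-yl]oxy}benzoate | CC(=O)c1c(OC)cc(OC)cc1OC(=O)c1ccc(Oc2c(OC(C)C)cc3oc(-c4ccc(OC(C)C)cc4)cc(=O)c3c2OC(C)C)cc1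
F10 | step 15 | 1-(2-hydroxy-4,6-dimethoxyphenyl)-3-(4-{[5,7-diisopropoxy-2-(4-isopropoxyphenyl)-4-oxo-4H-chromen-6-yl]oxy}phenyl)propane-1,3-dione | COc1cc(O)c(C(=O)CC(=O)c2ccc(Oc3c(OC(C)C)cc4oc(-c5ccc(OC(C)C)cc5)cc(=O)c4c3OC(C)C)cc2)c(OC)c1
A1 | alternative 1 | 4-({7-(benzyloxy)-2-[4-(benzyloxy)phenyl]-5-hydroxy-4-oxo-4H-chromen-6-yl}oxy)-2H-pyran-2-one | O=c1cc(Oc2c(OCc3ccccc3)cc3oc(-c4ccc(OCc5ccccc5)cc4)cc(=O)c3c2O)cco1
A2 | alternative 1 | 2-ethynyl-5,7-dimethoxy-4H-chromen-4-one | COc1cc(OC)c2c(=O)cc(C#C)oc2c1
A3 | alternative 1 | 5-O-methyl-7'',4'''-di-O-benzylneocryptomerin | COc1cc(OC)c2c(=O)cc(-c3ccc(Oc4c(OCc5ccccc5)cc5oc(-c6ccc(OCc7ccccc7)cc6)cc(=O)c5c4O)cc3)oc2c1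
A4 | alternative 2 | methyl 4-{6-isopropoxy-3-[3-(4-isopropoxyphenyl)-3-oxopropanoyl]-2-methoxyphenoxy}benzoate | COC(=O)c1ccc(Oc2c(OC(C)C)ccc(C(=O)CC(=O)c3ccc(OC(C)C)cc3)c2OC)cc1
A5 | alternative 2 | methyl 4-({7-isopropoxy-2-[4-(isopropoxy)phenyl]-5-methoxy-4-oxo-4H-chromen-6-yl}oxy)benzoate | COC(=O)c1ccc(Oc2c(OC(C)C)cc3oc(-c4ccc(OC(C)C)cc4)cc(=O)c3c2OC)cc1
A6 | alternative 3 | 6-{4-[4-({5,7-bis(benzyloxy)-2-[4-(benzyloxy)phenyl]-4-oxo-4H-chromen-6-yl}oxy)phenyl]-2-oxobut-3-yn-1-yl}-4-methoxy-2H-pyran-2-one | COc1cc(=O)oc(CC(=O)C#Cc2ccc(Oc3c(OCc4ccccc4)cc4oc(-c5ccc(OCc6ccccc6)cc5)cc(=O)c4c3OCc3ccccc3)cc2)c1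
A7 | alternative 3 | 5'',7'',4'''-tri-O-benzylneocryptomerin | COc1cc(O)c2c(=O)cc(-c3ccc(Oc4c(OCc5ccccc5)cc5oc(-c6ccc(OCc7ccccc7)cc6)cc(=O)c5c4OCc4ccccc4)cc3)oc2c1
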